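Numbering used throughout: indane atoms C1–C3 and C3a–C7a (ring A sits on C1), carbinol carbon C8, and primed locants O1', C2', C3', C3a'–C7a' for the dihydrobenzofuran. Compound numbers are those of the steps and of the compound list.

## Analysis of the target

The target (32) is a resveratrol trimer in which an indane (benzo ring F, hydroxyls on C5 and C7) is joined through C2 to C4' of a 2',3'-dihydrobenzofuran (benzo ring B, hydroxyl on C6'). Ring A (4-hydroxyphenyl) sits on C1, the carbinol carbon C8 with ring C (4-hydroxyphenyl) on C3, ring D (3,5-dihydroxyphenyl) on C3' and ring E (4-hydroxyphenyl) on C2'. There are six stereocentres in two clusters: C1, C2 and C3 are all-trans (1S,2R,3S) with the exocyclic C8 (S) next to C3, and C2' and C3' are trans (2'R,3'R); the C2–C4' bond separates the clusters, so neither can be relied on to control the other. The sensitive sites are the seven phenols, the 4-hydroxybenzylic alcohol at C8 and the benzylic ether C2'–O1' (both ionise to quinone methides in acid), and the doubly benzylic C1–H and C3'–H. The central difficulty is the C2–C4' bond: it links a secondary ring carbon flanked by two substituted carbons to an aryl carbon whose neighbour C3a' carries the branched C3', a very poor setting for a cross-coupling. The strategy rests on ring B, a resorcinol with oxygen on C6' and C7a', hydrogen on C5' and C7', and carbon substituents on the adjacent C4' (bond to C2) and C3a' (bond to C3'). This is the pattern formed when a 1,3-dioxygenated diene (C5'–C6'–C7'–C7a') adds across an acetylenic ketone (C4'≡C3a'–C3'=O). Ring B can therefore be grown on the finished indane from an alkyne on C2, so that the hindered bond is made while C4' is still an sp carbon.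

## Retrosynthetic reasoning

The last bond to be made is C8–H. The 4-hydroxybenzylic alcohol of 32 would not survive a Lewis-acid deprotection, so 32 is traced back to ketone 31, whose carbonyl group protects C8 against ionisation. The forward step is a catalyst-controlled transfer hydrogenation that has to tolerate seven free phenols and decide C8 against whatever bias C3 exerts.

The seven O–H bonds of 31 are traced back to the methyl ethers of 30. Methyl ethers pass unchanged through the Lewis acid, the organometallic reagents, the hydrides and the bases of the route. They are cleaved at the ketone stage, where C8 cannot ionise; the forward cleavage must leave C2'–O1' closed or let it reclose.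

In 30 the bond from C8 to ring C is cut, which leads to aldehyde 27 and the aryl Grignard reagent 28, with alcohol 29 between them. C8 is thus the hydroxymethyl carbon on C3, which travels as a pivalate from 9 to 25 and is unmasked through 26. C3 is enolisable in 27 and 30, but it sits trans to the large C2 substituent, which is the stable arrangement.

The dihydrofuran ring of 25 is opened at C3'–C2' and C2'–O1'. This one-carbon disconnection leaves the o-quinone methide 24 (C3' electrophile, O1' nucleophile) and the sulfonium salt 23, whose ylide brings C2' with ring E. 24 is released from sulfone 18, which comes through benzhydrol 17 from the 2-hydroxybenzophenone 16; the ketone and the phenol of 16 are exactly the two handles needed. The indane cannot be expected to distinguish the faces of C3', so the sulfide of 23 is chiral (21, from 19 through 20, alkylated with 22), and the forward step must deliver the trans ring under reagent control.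

Ring B of 16 is cut at C4'–C5' and C3a'–C7a' (the key disconnection). This removes the whole ring and leaves ynone 12 and diene 14 (from 13); the cycloadduct 15 aromatises by elimination and desilylation. The cut is made here and not at C2–C4' because it turns the hindered aryl–alkyl bond into a bond between C2 and an sp carbon, which can be formed long before the ring exists. The forward reaction needs only regiocontrol, which the polarisation of both partners supplies.

12 is cut between the alkyne and the carbonyl carbon into the terminal alkyne 10 and the acid chloride 11, which brings C3' and ring D.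

The indane ring of 10 is opened at C1–C7a, giving the open-chain silyl ether 9; in the forward direction ring F attacks a 4-methoxybenzylic cation at C1. The ring is closed on an open chain and not on a lactone. With a lactone across C2–C3 in place, closure would force a cis ring fusion and put ring A on the face opposite to the C3 side chain, a relation that no epimerisation at C2 can correct. The open chain instead transcribes a trans C2/C3 relation and lets C1 form trans to C2.

The ethynyl group of 9 (from alcohol 8) is traced back to the carbonyl carbon of lactone 6 through lactol 7. Reduction and one-carbon homologation open the ring and at the same time tell the two oxygenated carbons apart: the one on C2 becomes the alkyne, the one on C3 stays a protected alcohol and later becomes C8.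

6 is the silyl ether of aldol 5, which is cut at C1–C2 into lactone 3 and aldehyde 4. The five-membered enolate is attacked anti to the aryl group on C3, which sets C2 trans to C3. The carbinol carbon C1 is left uncontrolled, since it is flattened later.

3 is cut at C3–C3a into butenolide 1 and boronic acid 2. A catalytic asymmetric conjugate arylation sets C3, the one stereocentre of the indane part that comes from a chiral catalyst; C2 and C1 follow from it.

## Alternatives that were turned down

Alternative 1: The dihydrobenzofuran is made as a separate fragment by ring contraction of a flavanone, the bond formed being C3'–C3a'.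
- Forward key step: the (2R)-flavanone A1 is treated with PhI(OAc)2 and H2SO4 in trimethyl orthoformate. The enol ether is iodinated at C3 anti to the C2 aryl group, the benzo ring migrates from C4 to C3 as iodobenzene leaves, and C4 ends as a methyl ester on the contracted ring, giving the trans ester A2.
- For: the trans relation of C2' and C3' and the absolute configuration of C2' come from an easily made enantioenriched flavanone and a stereospecific 1,2-shift. On this point it is stronger than the chosen route, where these centres depend on a chiral ylide meeting a hindered quinone methide.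
- Against: A2 carries an ester carbon on C3' where the target has ring D, and an oxygen on C4' where the target has the bond to C2. The ester must be exchanged for an aryl group at a stereocentre. C4' (as a triflate after debenzylation), now flanked by the substituted C3', must then be joined to the secondary C2 of an indane, which is the bond that is hardest to make by coupling.
- Comparison: the chosen strategy gives up the secure dihydrofuran stereochemistry. It offers in its place a C2–C4' bond that needs no cross-coupling and a ring B in which every atom delivered is kept, with fewer concession steps.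

Alternative 2: The indane ring is closed last, at C3–C3a, together with the bond from C8 to ring C.
- Forward key step: the acyclic precursor A3 holds C1, C2 and the complete dihydrobenzofuran, a triflate on ring F at C3a and an (E)-alkenyl pinacol boronate C3=C8. The Grignard reagent 28 converts the boronate into its ate complex, and zerovalent palladium generated from Pd(OAc)2 and MandyPhos inserts into the triflate. The arylpalladium species then attacks C3 while the 4-methoxyphenyl group shifts from boron to C8, which closes the five-membered ring and gives A4.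
- For: two bonds and the stereocentres C3 and C8 are set in one catalyst-controlled step, and oxidation of the C–B bond with retention gives the C8 carbinol directly. For C8 this is clearly shorter than steps 17 to 22 of the chosen route, so it is stronger there.
- Against: A3 has to be assembled first, so the hindered C2–C4' bond and the C1/C2 relation must be made on an open chain without a ring to guide them. The metallate shift is an intermolecular coupling by design; in a ring-closing version it must outrun direct aryl–aryl transfer and Heck-type insertion. The chiral ligand also has to work with or against the existing centre C2.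
- Comparison: the chosen strategy is longer at C8. In return it puts its one uncertain bond construction on a reaction class with firm regiochemical rules, and it builds C1–C3 as a ring before anything hindered is attached.

Alternative 3: The indane is closed at C1–C2 with the free phenol of ring A as the activating group.
- Forward key step: in the precursor A5, ring F carries the 4-hydroxybenzhydryl alcohol (C1) and, ortho to it, the ketone C3 whose α-methylene C2 already bears ring B. A chiral phosphoric acid dehydrates the alcohol to the p-quinone methide and directs the enol to add through C2 to C1, closing the five-membered ring as the trans-2,3-disubstituted indan-1-one A6.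
- For: the key step is catalytic and uses a phenol that the target has anyway. Like the chosen strategy it avoids a hindered coupling, since C2 is an unhindered benzylic methylene when it is bonded to ring B; on that point the two are equal.
- Against: A6 has a carbonyl group at C3, so the C3–C8 bond and the stereocentres C3 and C8 are still missing. Installing them means adding a carbon nucleophile to a hindered, enolisable ketone and then removing the tertiary hydroxyl with hydride, which would enter anti to the C2 aryl group and leave the C8 side chain cis to it. Ring A must also be the only unprotected phenol, and the catalyst has to cope with a precursor that is already chiral.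
- Comparison: the chosen strategy carries the carbon that becomes C8 on C3 from the first step, with its configuration fixed before the ring is closed, and offers that in place of the shorter ring closure.

Key step: step 10

Assumption: the ylide of 23 is taken to react with the o-quinone methide 24 through the same face as it does with aldehydes (S,S-configured stilbene oxides, which corresponds to 2'R here); if the sense were opposite, the enantiomeric salt made from (2R,5R)-hexane-2,5-diol would be used.

## Route

Step 1
Reactants: 1 2(5H)-furanone; 2 3,5-dimethoxyphenylboronic acid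
Product: 3 (S)-4-(3,5-dimethoxyphenyl)dihydrofuran-2(3H)-one
Conditions: Rh(acac)(C2H4)2 (3 mol %), (S)-BINAP, dioxane/H2O (10:1), 100 °C
Reagents that add atoms: none
Why: Hayashi–Miyaura asymmetric 1,4-addition: the arylrhodium species formed by transmetalation inserts the butenolide C=C and is hydrolysed. (S)-BINAP is the ligand enantiomer that gives S-configured β-aryl products from cyclic enones and lactones, and it sets C3.

Step 2
Reactants: 3 (S)-4-(3,5-dimethoxyphenyl)dihydrofuran-2(3H)-one; 4 4-methoxybenzaldehyde
Product: 5 (3S,4S)-4-(3,5-dimethoxyphenyl)-3-[hydroxy(4-methoxyphenyl)methyl]dihydrofuran-2(3H)-one (3,4-trans, both carbinol epimers)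
Conditions: LiN(i-Pr)2, THF, −78 °C; then 4; AcOH, −78 °C
Reagents that add atoms: none
Why: Aldol addition of the lactone lithium enolate; the aldehyde approaches anti to the aryl group on the neighbouring ring carbon, which sets C2 trans to C3. The carbinol carbon (future C1) forms as a mixture, which does not matter because it becomes a cation in step 7.

Step 3
Reactants: 5 trans-aldol lactone
Product: 6 (3S,4S)-3-[(tert-butyldimethylsilyloxy)(4-methoxyphenyl)methyl]-4-(3,5-dimethoxyphenyl)dihydrofuran-2(3H)-one
Conditions: TBSOTf, 2,6-lutidine, CH2Cl2, −78 → 0 °C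
Reagents that add atoms: tert-butyldimethylsilyl trifluoromethanesulfonate, CC(C)(C)[Si](C)(C)OS(=O)(=O)C(F)(F)F
Why: Silylation of the secondary alcohol blocks retro-aldol cleavage in steps 4 and 5, and the silyloxy group later serves as the leaving group at C1.

Step 4
Reactants: 6 silylated aldol lactone
Product: 7 (3S,4S)-3-[(tert-butyldimethylsilyloxy)(4-methoxyphenyl)methyl]-4-(3,5-dimethoxyphenyl)tetrahydrofuran-2-ol (lactol, both anomers)
Conditions: i-Bu2AlH, CH2Cl2, −78 °C; then H2O
Reagents that add atoms: none
Why: Partial reduction of a γ-lactone to the lactol; at low temperature the aluminium hemiacetal is stable until work-up, so over-reduction to the diol is avoided.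

Step 5
Reactants: 7 lactol
Product: 8 (2S,3R)-3-[(tert-butyldimethylsilyloxy)(4-methoxyphenyl)methyl]-2-(3,5-dimethoxyphenyl)pent-4-yn-1-ol
Conditions: dimethyl (1-diazo-2-oxopropyl)phosphonate, K2CO3, MeOH, 0 °C → rt
Reagents that add atoms: dimethyl (1-diazo-2-oxopropyl)phosphonate, COP(=O)(OC)C(=[N+]=[N-])C(C)=O
Why: Ohira–Bestmann homologation of the open hydroxy-aldehyde form of the lactol. It turns the former lactone carbon into the ethynyl group on C2 and releases the primary alcohol of the C3 side chain, which tells the two oxygenated carbons apart.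

Step 6
Reactants: 8 alkynol
Product: 9 (2S,3R)-3-[(tert-butyldimethylsilyloxy)(4-methoxyphenyl)methyl]-2-(3,5-dimethoxyphenyl)pent-4-yn-1-yl pivalate
Conditions: PivCl, Et3N, DMAP (cat.), CH2Cl2, 0 °C → rt
Reagents that add atoms: pivaloyl chloride, CC(C)(C)C(=O)Cl
Why: Acylation of the primary alcohol. An ester is chosen over a silyl ether because its oxygen does not capture the benzylic cation of step 7, and a pivalate over an acetate because it survives the hydride and base steps up to step 17.

Step 7
Reactants: 9 open-chain silyl ether pivalate
Product: 10 all-trans (1S,2R,3S)-2-ethynyl-5,7-dimethoxy-1-(4-methoxyphenyl)-3-(pivaloyloxymethyl)indane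
Conditions: BF3·OEt2 (20 mol %), CH2Cl2, −78 → −20 °C
Reagents that add atoms: none
Why: Ionisation of the benzylic silyl ether gives a 4-methoxybenzylic cation, which an ortho carbon of the 3,5-dimethoxyphenyl ring captures in a five-membered Friedel–Crafts ring closure (intramolecular benzylation of an electron-rich arene). C2 and C3 keep the trans relation written into the lactone. C1 forms trans to C2 because the arene attacks the cation through the conformer with C2–H in the plane of the cation, anti to the ethynyl group.

Step 8
Reactants: 10 indanyl alkyne; 11 3,5-dimethoxybenzoyl chloride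
Product: 12 1-(3,5-dimethoxyphenyl)-3-[(1S,2R,3S)-5,7-dimethoxy-1-(4-methoxyphenyl)-3-(pivaloyloxymethyl)indan-2-yl]prop-2-yn-1-one
Conditions: PdCl2(PPh3)2 (2 mol %), CuI (4 mol %), Et3N (1.2 equiv), THF, rt
Reagents that add atoms: none
Why: Sonogashira-type acylation of a terminal alkyne with an acid chloride (copper acetylide, acylpalladium, reductive elimination) gives the conjugated ynone. Room temperature and little excess amine keep the propargylic C2–H from isomerising to the allenyl ketone.

Step 9
Reactants: 13 methyl (E)-3-methoxybut-2-enoate
Product: 14 1,3-dimethoxy-1-(trimethylsilyloxy)buta-1,3-diene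
Conditions: LiN(i-Pr)2, THF, −78 °C; then Me3SiCl
Reagents that add atoms: chlorotrimethylsilane, C[Si](C)(C)Cl
Why: γ-Deprotonation of the β-methoxy enoate and O-silylation of the dienolate give the silyl ketene acetal diene.

Step 10
Reactants: 12 indan-2-yl ynone; 14 1,3-dimethoxy-1-(trimethylsilyloxy)buta-1,3-diene
Product: 16 (1S,2R,3S)-2-[2-(3,5-dimethoxybenzoyl)-3-hydroxy-5-methoxyphenyl]-5,7-dimethoxy-1-(4-methoxyphenyl)-3-(pivaloyloxymethyl)indane, via silyl ketal cyclohexadiene 15 (not isolated)
Conditions: 14 (3 equiv), toluene, 90 °C; then CF3CO2H (cat.), wet CH2Cl2, rt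
Reagents that add atoms: none
Why: Normal-demand [4+2] cycloaddition of the electron-rich diene 14 with the electron-poor alkyne of 12, asynchronous: the unsubstituted CH2 terminus of 14, which has the largest HOMO coefficient, bonds first to the β-carbon of the ynone, which has the largest LUMO coefficient and carries the indanyl group (C5'–C4'), and the ketene acetal carbon then bonds to the α-carbon (C7a'–C3a'). The six-membered ring B is thus closed by an intermolecular cycloaddition that forms both ring bonds, giving the 1,4-cyclohexadiene 15 with a mixed methyl silyl ketal at C7a'; acid then cleaves the ketal to the dienone, which tautomerises through the C5' methylene to the phenol. The closest known reaction type is the Diels–Alder/aromatisation of 1,3-dioxygenated 1-silyloxydienes with acetylenic ketones and esters to resorcinol monoethers. No stereocentre is created: the ketal carbon of 15 is lost on aromatisation, and C1–C3 are not touched under neutral thermal conditions. The only selectivity required is regioselectivity, and it is secured twice over, electronically by the matched polarisation of the two partners and sterically because the hindered β-carbon meets the unhindered CH2 terminus. Chemoselectivity for cycloaddition over 1,2-addition to the ketone is kept by working without a Lewis acid. The product carries the free C7a' phenol hydrogen-bonded to the C3' ketone, the two handles for the furan ring, and the C6' oxygen as its methyl ether.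

Step 11
Reactants: 16 2-hydroxybenzophenone
Product: 17 (1S,2R,3S)-2-{2-[(3,5-dimethoxyphenyl)(hydroxy)methyl]-3-hydroxy-5-methoxyphenyl}-5,7-dimethoxy-1-(4-methoxyphenyl)-3-(pivaloyloxymethyl)indane (both carbinol epimers)
Conditions: NaBH4, THF/MeOH, 0 °C → rt
Reagents that add atoms: none
Why: Borohydride reduction of the diaryl ketone to the o-hydroxybenzhydrol; the pivalate is inert. The new carbinol centre is irrelevant because it is flattened in step 16.

Step 12
Reactants: 17 o-hydroxybenzhydrol
Product: 18 (1S,2R,3S)-2-{2-[(3,5-dimethoxyphenyl)(p-tolylsulfonyl)methyl]-3-hydroxy-5-methoxyphenyl}-5,7-dimethoxy-1-(4-methoxyphenyl)-3-(pivaloyloxymethyl)indane (both sulfone epimers)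
Conditions: p-TolSO2H, CH2Cl2, rt
Reagents that add atoms: p-toluenesulfinic acid, Cc1ccc(cc1)S(=O)O
Why: The acid ionises the doubly activated benzhydrol and the sulfinate captures the cation at sulfur, giving the bench-stable sulfone that is the standard base-triggered o-quinone methide precursor. Capture by the soft sulfinate is faster than attack by a neighbouring arene.

Step 13
Reactants: 19 (2S,5S)-hexane-2,5-diol
Product: 20 (2S,5S)-hexane-2,5-diyl dimethanesulfonate
Conditions: MsCl, Et3N, CH2Cl2, 0 °C
Reagents that add atoms: methanesulfonyl chloride, CS(=O)(=O)Cl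
Why: Mesylation of both secondary alcohols with retention at carbon.

Step 14
Reactants: 20 dimesylate
Product: 21 (2R,5R)-2,5-dimethylthiolane
Conditions: Na2S·9H2O, DMSO, rt → 40 °C
Reagents that add atoms: sodium sulfide, [Na+].[Na+].[S-2]
Why: Double SN2 displacement by sulfide with inversion at both carbons closes the thiolane and gives the C2-symmetric (2R,5R) sulfide.

Step 15
Reactants: 21 (2R,5R)-2,5-dimethylthiolane; 22 4-methoxybenzyl alcohol
Product: 23 (2R,5R)-1-(4-methoxybenzyl)-2,5-dimethylthiolan-1-ium tetrafluoroborate
Conditions: HBF4·OEt2, CH2Cl2, 0 °C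
Reagents that add atoms: tetrafluoroboric acid (diethyl ether complex), F[B-](F)(F)F.[H+]
Why: The acid ionises the 4-methoxybenzylic alcohol and the sulfide captures the cation. C2 symmetry makes the two sulfur lone pairs equivalent, so a single sulfonium salt forms, kept as its non-nucleophilic tetrafluoroborate.

Step 16
Reactants: 18 sulfone; 23 chiral 4-methoxybenzyl sulfonium salt
Product: 25 (1S,2R,3S)-2-[(2R,3R)-3-(3,5-dimethoxyphenyl)-6-methoxy-2-(4-methoxyphenyl)-2,3-dihydrobenzofuran-4-yl]-5,7-dimethoxy-1-(4-methoxyphenyl)-3-(pivaloyloxymethyl)indane, via o-quinone methide 24 (not isolated)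
Conditions: 23 (1.5 equiv), Cs2CO3 (3 equiv), CH2Cl2, −20 °C → rt
Reagents that add atoms: none
Why: Base eliminates sulfinate from 18 to the o-quinone methide 24 and deprotonates 23; the benzylic ylide adds to C3' and the phenoxide displaces the sulfide at C2' (5-exo-tet), the known [4+1] annulation of o-quinone methides with sulfur ylides. The C2-symmetric sulfide fixes the reacting face of the ylide carbon (C2', R after inversion), and the anti-selective addition and ring closure set C3' trans to it (R). The indane is expected to add little bias; in the conformer with C2–H eclipsing C3a', the face of C3' that leads to 3'R is the one remote from ring A, so substrate and reagent should not be opposed.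

Step 17
Reactants: 25 dihydrobenzofuran pivalate
Product: 26 primary alcohol (hydroxymethyl group on C3)
Conditions: i-Bu2AlH, CH2Cl2, −78 °C; then H2O
Reagents that add atoms: none
Why: Reductive cleavage of the pivalate; no other group in 25 reacts with the hydride.

Step 18
Reactants: 26 primary alcohol
Product: 27 aldehyde (formyl group on C3)
Conditions: Dess–Martin periodinane, CH2Cl2, 0 °C → rt
Reagents that add atoms: none
Why: Dess–Martin oxidation under non-basic conditions. C3 is enolisable in the aldehyde but already has the stable trans relation to C2.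

Step 19
Reactants: 27 aldehyde; 28 4-methoxyphenylmagnesium bromide
Product: 29 secondary alcohol at C8 (both C8 epimers)
Conditions: THF, −78 → 0 °C; then H2O
Reagents that add atoms: none
Why: 1,2-Addition of the aryl Grignard reagent at low temperature, where addition outruns enolisation of the α-aryl aldehyde. The C8 configuration is not controlled since it is erased in step 20.

Step 20
Reactants: 29 secondary alcohol
Product: 30 heptamethyl ether of the C8 ketone
Conditions: Dess–Martin periodinane, CH2Cl2, rt
Reagents that add atoms: none
Why: Oxidation of the benzylic alcohol to the aryl ketone; C3 stays trans to C2, which is the stable arrangement.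

Step 21
Reactants: 30 heptamethyl ketone
Product: 31 heptaphenol ketone
Conditions: BBr3 (excess), CH2Cl2, −78 °C → rt; then H2O
Reagents that add atoms: none
Why: Lewis acid–base complexation of each methyl ether and SN2 attack of bromide on methyl. Each cleaved ether becomes an aryloxyborane, a weaker donor, which lowers the tendency of C2'–O1' to ionise, and a ring that does open can reclose to the stable trans isomer. The C8 ketone cannot ionise.

Step 22
Reactants: 31 heptaphenol ketone
Product: 32 target, (1S,2R,3S,8S,2'R,3'R)
Conditions: RuCl[(S,S)-TsDPEN](p-cymene) (5 mol %), HCO2H/Et3N (5:2), DMF, 30 °C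
Reagents that add atoms: none
Why: Asymmetric transfer hydrogenation of an aryl alkyl ketone by the bifunctional ruthenium hydride/amine catalyst. With the (S,S)-ligand the aryl group is held by a CH–π contact with the cymene ligand and hydride is delivered to give the S carbinol, as with simple aryl alkyl ketones. The weakly acidic formate medium leaves the phenols protonated.

## Compound list

1 | 2(5H)-furanone | O=C1OCC=C1 | starting material
2 | 3,5-dimethoxyphenylboronic acid | COc1cc(OC)cc(B(O)O)c1 | starting material
3 | (S)-4-(3,5-dimethoxyphenyl)dihydrofuran-2(3H)-one | COc1cc(OC)cc([C@H]2COC(=O)C2)c1 | intermediate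
4 | 4-methoxybenzaldehyde | COc1ccc(C=O)cc1 | starting material
5 | (3S,4S)-4-(3,5-dimethoxyphenyl)-3-[hydroxy(4-methoxyphenyl)methyl]dihydrofuran-2(3H)-one; 3,4-trans, carbinol epimers | COc1ccc(C(O)[C@H]2C(=O)OC[C@@H]2c2cc(OC)cc(OC)c2)cc1 | intermediate
6 | (3S,4S)-3-[(tert-butyldimethylsilyloxy)(4-methoxyphenyl)methyl]-4-(3,5-dimethoxyphenyl)dihydrofuran-2(3H)-one | COc1ccc(C(O[Si](C)(C)C(C)(C)C)[C@H]2C(=O)OC[C@@H]2c2cc(OC)cc(OC)c2)cc1 | intermediate
7 | (3S,4S)-3-[(tert-butyldimethylsilyloxy)(4-methoxyphenyl)methyl]-4-(3,5-dimethoxyphenyl)tetrahydrofuran-2-ol; anomers | COc1ccc(C(O[Si](C)(C)C(C)(C)C)[C@H]2C(O)OC[C@@H]2c2cc(OC)cc(OC)c2)cc1 | intermediate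
8 | (2S,3R)-3-[(tert-butyldimethylsilyloxy)(4-methoxyphenyl)methyl]-2-(3,5-dimethoxyphenyl)pent-4-yn-1-ol | COc1ccc(C(O[Si](C)(C)C(C)(C)C)[C@@H](C#C)[C@H](CO)c2cc(OC)cc(OC)c2)cc1 | intermediate
9 | (2S,3R)-3-[(tert-butyldimethylsilyloxy)(4-methoxyphenyl)methyl]-2-(3,5-dimethoxyphenyl)pent-4-yn-1-yl pivalate | COc1ccc(C(O[Si](C)(C)C(C)(C)C)[C@@H](C#C)[C@H](COC(=O)C(C)(C)C)c2cc(OC)cc(OC)c2)cc1 | intermediate
10 | all-trans (1S,2R,3S)-2-ethynyl-5,7-dimethoxy-1-(4-methoxyphenyl)-3-(pivaloyloxymethyl)indane | COc1ccc([C@H]2c3c(OC)cc(OC)cc3[C@@H](COC(=O)C(C)(C)C)[C@@H]2C#C)cc1 | intermediate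
11 | 3,5-dimethoxybenzoyl chloride | COc1cc(OC)cc(C(Cl)=O)c1 | starting material
12 | 1-(3,5-dimethoxyphenyl)-3-[(1S,2R,3S)-5,7-dimethoxy-1-(4-methoxyphenyl)-3-(pivaloyloxymethyl)indan-2-yl]prop-2-yn-1-one; all-trans | COc1ccc([C@H]2c3c(OC)cc(OC)cc3[C@@H](COC(=O)C(C)(C)C)[C@@H]2C#CC(=O)c2cc(OC)cc(OC)c2)cc1 | intermediate
13 | methyl (E)-3-methoxybut-2-enoate | CO/C(C)=C/C(=O)OC | starting material
14 | 1,3-dimethoxy-1-(trimethylsilyloxy)buta-1,3-diene | C=C(OC)C=C(OC)O[Si](C)(C)C | intermediate
15 | cycloadduct: cyclohexa-1,4-diene with the C7a' methyl trimethylsilyl ketal, the C6' enol ether, the C3a' aroyl group and the indan-2-yl group on C4'; ketal epimers | COc1ccc([C@H]2c3c(OC)cc(OC)cc3[C@@H](COC(=O)C(C)(C)C)[C@@H]2C2=C(C(=O)c3cc(OC)cc(OC)c3)C(OC)(O[Si](C)(C)C)C=C(OC)C2)cc1 | intermediate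
16 | (1S,2R,3S)-2-[2-(3,5-dimethoxybenzoyl)-3-hydroxy-5-methoxyphenyl]-5,7-dimethoxy-1-(4-methoxyphenyl)-3-(pivaloyloxymethyl)indane | COc1ccc([C@H]2c3c(OC)cc(OC)cc3[C@@H](COC(=O)C(C)(C)C)[C@@H]2c2cc(OC)cc(O)c2C(=O)c2cc(OC)cc(OC)c2)cc1 | intermediate
17 | benzhydrol from 16; (1S,2R,3S), carbinol epimers | COc1ccc([C@H]2c3c(OC)cc(OC)cc3[C@@H](COC(=O)C(C)(C)C)[C@@H]2c2cc(OC)cc(O)c2C(O)c2cc(OC)cc(OC)c2)cc1 | intermediate
18 | p-tolyl sulfone from 17; (1S,2R,3S), sulfone epimers | COc1ccc([C@H]2c3c(OC)cc(OC)cc3[C@@H](COC(=O)C(C)(C)C)[C@@H]2c2cc(OC)cc(O)c2C(c2cc(OC)cc(OC)c2)S(=O)(=O)c2ccc(C)cc2)cc1 | intermediate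
19 | (2S,5S)-hexane-2,5-diol | C[C@H](O)CC[C@H](C)O | starting material
20 | (2S,5S)-hexane-2,5-diyl dimethanesulfonate | C[C@H](OS(C)(=O)=O)CC[C@H](C)OS(C)(=O)=O | intermediate
21 | (2R,5R)-2,5-dimethylthiolane | C[C@@H]1CC[C@@H](C)S1 | intermediate
22 | 4-methoxybenzyl alcohol | COc1ccc(CO)cc1 | starting material
23 | (2R,5R)-1-(4-methoxybenzyl)-2,5-dimethylthiolan-1-ium tetrafluoroborate | COc1ccc(C[S+]2[C@H](C)CC[C@H]2C)cc1.F[B-](F)(F)F | intermediate
24 | o-quinone methide: ring B as 6-(3,5-dimethoxybenzylidene)-3-methoxycyclohexa-2,4-dienone bearing the (1S,2R,3S)-indan-2-yl group on C4' | COc1ccc([C@H]2c3c(OC)cc(OC)cc3[C@@H](COC(=O)C(C)(C)C)[C@@H]2C2=CC(OC)=CC(=O)C2=Cc2cc(OC)cc(OC)c2)cc1 | intermediate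
25 | (1S,2R,3S)-2-[(2R,3R)-3-(3,5-dimethoxyphenyl)-6-methoxy-2-(4-methoxyphenyl)-2,3-dihydrobenzofuran-4-yl]-5,7-dimethoxy-1-(4-methoxyphenyl)-3-(pivaloyloxymethyl)indane | COc1ccc([C@H]2c3c(OC)cc(OC)cc3[C@@H](COC(=O)C(C)(C)C)[C@@H]2c2cc(OC)cc3c2[C@@H](c2cc(OC)cc(OC)c2)[C@H](c2ccc(OC)cc2)O3)cc1 | intermediate
26 | primary alcohol from 25 (hydroxymethyl on C3); (1S,2R,3S,2'R,3'R) | COc1ccc([C@H]2c3c(OC)cc(OC)cc3[C@@H](CO)[C@@H]2c2cc(OC)cc3c2[C@@H](c2cc(OC)cc(OC)c2)[C@H](c2ccc(OC)cc2)O3)cc1 | intermediate
27 | aldehyde from 26 (formyl on C3); (1S,2R,3S,2'R,3'R) | COc1ccc([C@H]2c3c(OC)cc(OC)cc3[C@@H](C=O)[C@@H]2c2cc(OC)cc3c2[C@@H](c2cc(OC)cc(OC)c2)[C@H](c2ccc(OC)cc2)O3)cc1 | intermediate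
28 | 4-methoxyphenylmagnesium bromide | COc1ccc([Mg]Br)cc1 | starting material
29 | heptamethyl ether of the target as a mixture of C8 epimers | COc1ccc([C@H]2c3c(OC)cc(OC)cc3[C@@H](C(O)c3ccc(OC)cc3)[C@@H]2c2cc(OC)cc3c2[C@@H](c2cc(OC)cc(OC)c2)[C@H](c2ccc(OC)cc2)O3)cc1 | intermediate
30 | heptamethyl ether of the C8 ketone; (1S,2R,3S,2'R,3'R) | COc1ccc([C@H]2c3c(OC)cc(OC)cc3[C@@H](C(=O)c3ccc(OC)cc3)[C@@H]2c2cc(OC)cc3c2[C@@H](c2cc(OC)cc(OC)c2)[C@H](c2ccc(OC)cc2)O3)cc1 | intermediate
31 | heptaphenol C8 ketone; (1S,2R,3S,2'R,3'R) | Oc1ccc([C@H]2c3c(O)cc(O)cc3[C@@H](C(=O)c3ccc(O)cc3)[C@@H]2c2cc(O)cc3c2[C@@H](c2cc(O)cc(O)c2)[C@H](c2ccc(O)cc2)O3)cc1 | intermediate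
32 | CNP0175860.1; (1S,2R,3S,8S,2'R,3'R) | Oc1ccc([C@H]2c3c(O)cc(O)cc3[C@@H]([C@H](O)c3ccc(O)cc3)[C@@H]2c2cc(O)cc3c2[C@@H](c2cc(O)cc(O)c2)[C@H](c2ccc(O)cc2)O3)cc1 | target

## Step count and least certain steps

Total: 22 steps. Longest linear sequence: 18 steps (1–8, 10–12, 16–22); step 9 and steps 13–15 prepare the diene and the sulfonium salt.

Step 10 (key step).
- What may go wrong: slow cycloaddition at the β-carbon, which carries a branched secondary alkyl group, so that thermal decay of the diene competes; conjugate addition without ring closure; or aromatisation by loss of the silyloxy group instead of the methoxy group, which would leave C7a' as a methyl ether.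
- Fallback (from 12 and 13, back at 16): the same two bonds are formed stepwise by anions. 13 is deprotonated with LiN(i-Pr)2 at −78 °C to lithium 1,3-dimethoxybuta-1,3-dien-1-olate F1, which adds through its γ-carbon to the β-carbon of 12 (Michael addition). The allenolate so formed acylates itself on the ester (Claisen-type ring closure with loss of methoxide), and the dienone tautomerises to 16 on acidic work-up.

Step 16.
- What may go wrong: transfer of the labile 4-methoxybenzyl group from sulfur to the phenoxide instead of ylide formation; slow addition to a quinone methide that is substituted on both sides of C3a', with capture of C3' by C4 of ring F competing; and insufficient facial control, because the indane hardly differentiates the faces of C3' and the outcome rests on the sulfide alone.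
- Fallback (from 16, back at 25): the ring is built stepwise. The phenol of 16 is protected as the methoxymethyl ether F2 (MOMCl, i-Pr2NEt). The ketone is converted into the 2,2-diaryloxirane F3 with the methylide from Me3SI and n-BuLi (Corey–Chaykovsky). ZnI2 rearranges it to the diarylacetaldehyde F4 (Meinwald rearrangement), and addition of 28 at −78 °C gives the 4-methoxybenzylic alcohol F5. HCl in methanol then removes the acetal and ionises the benzylic alcohol, and the phenol closes the ring to the trans-dihydrobenzofuran 25. C3' is not under reagent control in this sequence: it is enolisable in F4, and the C3' epimers of 25 would have to be separated.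

Step 5 (with consequences for step 7).
- What may go wrong: epimerisation at C2 or β-elimination of the silyloxy group in the open hydroxy-aldehyde form of the lactol under carbonate in methanol, which would scramble the C2/C3 relation. Linked to this, the slim ethynyl group may direct ring A less well in the ring closure of step 7.
- Fallback (from 5, back at 10): the ring is closed before the alkyne exists. LiAlH4 reduces 5 to the triol F6. 2,2-Dimethoxypropane with pyridinium p-toluenesulfonate ties the benzylic hydroxyl and the hydroxymethyl group on C2 into the six-membered acetonide F7, and the remaining primary alcohol is pivaloylated to F8. BF3·OEt2 opens the benzylic C–O bond of the acetonide and closes the indane to the alcohol F9, with the bulkier oxygenated methylene on C2 directing ring A. Dess–Martin oxidation gives the aldehyde F10, in which all-trans is the stable arrangement, and the Ohira–Bestmann reagent converts it into 10.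

Step 21.
- What may go wrong: ionisation of the benzylic ether C2'–O1' by the Lewis acid followed by elimination or Friedel–Crafts capture instead of reclosure, and incomplete cleavage of seven ethers.
- Fallback (from 30, back at 32): the order is reversed and the cleavage made nucleophilic. 30 is reduced as in step 22 to the heptamethyl ether F11 of the target, and the methyl groups are then removed with NaSEt in DMF at 150 °C, conditions under which neither the carbinol nor the benzylic ether can ionise.

Step 22.
- What may go wrong: low conversion of an electron-rich, α-branched aryl ketone; the substrate bias of C3 overriding the catalyst; and acid-induced ionisation of the product carbinol in the formate medium.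
- Fallback (from 31, back at 32): 31 is peracetylated (Ac2O, pyridine) to the heptaacetate F12. This is reduced with the stoichiometric chiral borane (−)-Ipc2BCl to the acetylated carbinol F13, and the acetates are removed with K2CO3 in methanol at 0 °C.

## Further compounds

F1 | step 10 | lithium 1,3-dimethoxybuta-1,3-dien-1-olate | C=C(OC)C=C(OC)[O-].[Li+]
F2 | step 16 | methoxymethyl ether of 16: (1S,2R,3S)-2-[2-(3,5-dimethoxybenzoyl)-5-methoxy-3-(methoxymethoxy)phenyl]-5,7-dimethoxy-1-(4-methoxyphenyl)-3-(pivaloyloxymethyl)indane | COc1ccc([C@H]2c3c(OC)cc(OC)cc3[C@@H](COC(=O)C(C)(C)C)[C@@H]2c2cc(OC)cc(OCOC)c2C(=O)c2cc(OC)cc(OC)c2)cc1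
F3 | step 16 | 2,2-diaryloxirane from F2 (epoxide epimers) | COc1ccc([C@H]2c3c(OC)cc(OC)cc3[C@@H](COC(=O)C(C)(C)C)[C@@H]2c2cc(OC)cc(OCOC)c2C2(CO2)c2cc(OC)cc(OC)c2)cc1
F4 | step 16 | diarylacetaldehyde from F3 (C3' epimers) | COc1ccc([C@H]2c3c(OC)cc(OC)cc3[C@@H](COC(=O)C(C)(C)C)[C@@H]2c2cc(OC)cc(OCOC)c2C(C=O)c2cc(OC)cc(OC)c2)cc1
F5 | step 16 | 2,2-diaryl-1-(4-methoxyphenyl)ethanol from F4 (C2' and C3' epimers) | COc1ccc([C@H]2c3c(OC)cc(OC)cc3[C@@H](COC(=O)C(C)(C)C)[C@@H]2c2cc(OC)cc(OCOC)c2C(C(O)c2ccc(OC)cc2)c2cc(OC)cc(OC)c2)cc1
F6 | step 5 | (2S,3R)-2-(3,5-dimethoxyphenyl)-3-[hydroxy(4-methoxyphenyl)methyl]butane-1,4-diol (carbinol epimers) | COc1ccc(C(O)[C@@H](CO)[C@H](CO)c2cc(OC)cc(OC)c2)cc1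
F7 | step 5 | (2S)-2-(3,5-dimethoxyphenyl)-2-[(5R)-4-(4-methoxyphenyl)-2,2-dimethyl-1,3-dioxan-5-yl]ethan-1-ol | COc1ccc(C2OC(C)(C)OC[C@H]2[C@H](CO)c2cc(OC)cc(OC)c2)cc1
F8 | step 5 | pivalate of F7 | COc1ccc(C2OC(C)(C)OC[C@H]2[C@H](COC(=O)C(C)(C)C)c2cc(OC)cc(OC)c2)cc1
F9 | step 5 | all-trans (1S,2R,3S)-2-(hydroxymethyl)-5,7-dimethoxy-1-(4-methoxyphenyl)-3-(pivaloyloxymethyl)indane | COc1ccc([C@H]2c3c(OC)cc(OC)cc3[C@@H](COC(=O)C(C)(C)C)[C@@H]2CO)cc1
F10 | step 5 | all-trans (1S,2R,3S)-2-formyl-5,7-dimethoxy-1-(4-methoxyphenyl)-3-(pivaloyloxymethyl)indane | COc1ccc([C@H]2c3c(OC)cc(OC)cc3[C@@H](COC(=O)C(C)(C)C)[C@@H]2C=O)cc1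
F11 | step 21 | heptamethyl ether of the target, (8S) | COc1ccc([C@H]2c3c(OC)cc(OC)cc3[C@@H]([C@H](O)c3ccc(OC)cc3)[C@@H]2c2cc(OC)cc3c2[C@@H](c2cc(OC)cc(OC)c2)[C@H](c2ccc(OC)cc2)O3)cc1
F12 | step 22 | heptaacetate of 31 | CC(=O)Oc1ccc([C@H]2c3c(OC(C)=O)cc(OC(C)=O)cc3[C@@H](C(=O)c3ccc(OC(C)=O)cc3)[C@@H]2c2cc(OC(C)=O)cc3c2[C@@H](c2cc(OC(C)=O)cc(OC(C)=O)c2)[C@H](c2ccc(OC(C)=O)cc2)O3)cc1
F13 | step 22 | heptaacetate of the target with free C8 hydroxyl, (8S) | CC(=O)Oc1ccc([C@H]2c3c(OC(C)=O)cc(OC(C)=O)cc3[C@@H]([C@H](O)c3ccc(OC(C)=O)cc3)[C@@H]2c2cc(OC(C)=O)cc3c2[C@@H](c2cc(OC(C)=O)cc(OC(C)=O)c2)[C@H](c2ccc(OC(C)=O)cc2)O3)cc1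
A1 | alternative 1 | (2R)-5-(benzyloxy)-7-methoxy-2-(4-methoxyphenyl)chroman-4-one | COc1ccc([C@H]2CC(=O)c3c(OCc4ccccc4)cc(OC)cc3O2)cc1
A2 | alternative 1 | methyl trans-(2R)-4-(benzyloxy)-6-methoxy-2-(4-methoxyphenyl)-2,3-dihydrobenzofuran-3-carboxylate | c1ccccc1COc1cc(OC)cc2c1[C@@H](C(=O)OC)[C@H](c1ccc(OC)cc1)O2
A3 | alternative 2 | acyclic precursor: (E)-alkenyl pinacol boronate C3=C8 on C2, ring F triflate at C3a, ring A on C1 and the complete dihydrobenzofuran on C2 | COc1ccc([C@@H](c2c(OC)cc(OC)cc2OS(=O)(=O)C(F)(F)F)[C@H](/C=C/B2OC(C)(C)C(C)(C)O2)c2cc(OC)cc3c2[C@@H](c2cc(OC)cc(OC)c2)[C@H](c2ccc(OC)cc2)O3)cc1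
A4 | alternative 2 | heptamethyl ether of the target skeleton with a pinacol boronate in place of the C8 hydroxyl | COc1ccc([C@H]2c3c(OC)cc(OC)cc3[C@@H]([C@H](B3OC(C)(C)C(C)(C)O3)c3ccc(OC)cc3)[C@@H]2c2cc(OC)cc3c2[C@@H](c2cc(OC)cc(OC)c2)[C@H](c2ccc(OC)cc2)O3)cc1
A5 | alternative 3 | 4-hydroxybenzhydryl alcohol on ring F with the ortho ketone C3 whose methylene C2 bears the dihydrobenzofuran | Oc1ccc(C(O)c2c(OC)cc(OC)cc2C(=O)Cc2cc(OC)cc3c2[C@@H](c2cc(OC)cc(OC)c2)[C@H](c2ccc(OC)cc2)O3)cc1
A6 | alternative 3 | trans-2-(dihydrobenzofuran-4-yl)-3-(4-hydroxyphenyl)-4,6-dimethoxyindan-1-one | Oc1ccc([C@H]2c3c(OC)cc(OC)cc3C(=O)[C@@H]2c2cc(OC)cc3c2[C@@H](c2cc(OC)cc(OC)c2)[C@H](c2ccc(OC)cc2)O3)cc1
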